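**Retrosynthetic overview**
- The strategy rests on ring C (C13–C14–C17–C22–C23): the quaternary gem-dimethyl carbon C14 is bonded to C17, which carries the tertiary carbinol C18. This is the pattern left by a C14 radical adding to a prenyl group on C23 with oxygen capture at C18, so ring C is cut last at C14–C17 and C18–O.
- The ring-C-open diene (isopropenyl on C13, prenyl on C23) comes from C7 acylation of the bicyclo[3.2.1]octanetrione with (R)-2-methylbutanoic acid.
- Ring A comes from a malonyl dichloride annulation (bonds C10–C8 and C23–C24) across the two α-carbons of a cyclopentanone (ring B) that carries the C10 methyl, C23 prenyl and C13 isopropenyl groups.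
- The cyclopentanone comes from cyclopent-2-en-1-one: a rhodium-catalysed asymmetric isopropenyl addition sets C13, and a temporary ester on C10 sends prenyl to C23 and methyl to C10.
- Ring order: B (present from the start), A (step 6), C (step 8).

Key step: step 8

Remark: atom labels follow the target SMILES with oxygens counted. The triketone is drawn as the C8 enol although its enol tautomers interconvert. C10 and C23 are epimerisable in the monocyclic intermediates, so only C13 has to be controlled before ring A is closed.

**Route**

Step 1
Reactants: 1 cyclopent-2-en-1-one; 2 4,4,5,5-tetramethyl-2-(prop-1-en-2-yl)-1,3,2-dioxaborolane (isopropenylboronic acid pinacol ester)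
Product: 3 (R)-3-(prop-1-en-2-yl)cyclopentan-1-one
Conditions: [Rh(cod)Cl]2 (cat.), (R)-BINAP, aq KOH, 1,4-dioxane/H2O, 50 °C
Reagents that add atoms: isopropenylboronic acid pinacol ester (2), CC(=C)B1OC(C)(C)C(C)(C)O1
Why: Hayashi–Miyaura rhodium-catalysed asymmetric 1,4-addition of an alkenylboron reagent to a 2-cycloalkenone, in which the BINAP-bound alkenylrhodium species adds to one enantioface of the enone and sets C13; the (R)-ligand is chosen because the established facial model (the S ligand gives S-3-substituted cycloalkanones) predicts the 3R ketone.

Step 2
Reactants: 3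
Product: 4 methyl (4R)-2-oxo-4-(prop-1-en-2-yl)cyclopentane-1-carboxylate (C1 epimers and enol form)
Conditions: NaH, (MeO)2CO, THF, reflux; aq HCl work-up
Reagents that add atoms: dimethyl carbonate, COC(=O)OC
Why: Claisen-type methoxycarbonylation of the ketone enolate, which should occur at the α-methylene remote from the isopropenyl-bearing carbon (the future C10) because acylation next to C13 is sterically retarded and the product is withdrawn as its stabilised enolate; any minor regioisomer would be removed by chromatography.

Step 3
Reactants: 4; 5 prenyl bromide (1-bromo-3-methylbut-2-ene)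
Product: 7 methyl (3S,4R)-1-methyl-3-(3-methylbut-2-en-1-yl)-2-oxo-4-(prop-1-en-2-yl)cyclopentane-1-carboxylate (both C1 epimers), via prenylated keto ester 6 (not isolated)
Conditions: NaH, THF, 0 °C; n-BuLi, 0 °C; 5, −20 to 0 °C; then MeI, rt
Reagents that add atoms: prenyl bromide (5), CC(C)=CCBr; iodomethane, CI
Why: Weiler dianion alkylation, in which the more basic γ-carbanion (the future C23, the only free α'-position) is prenylated first by SN2 displacement anti to the adjacent isopropenyl group and the remaining β-keto ester enolate is then C-methylated at C10, so that the ester decides which α-carbon receives which group.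

Step 4
Reactants: 7
Product: 8 (2S,3R)-5-methyl-2-(3-methylbut-2-en-1-yl)-3-(prop-1-en-2-yl)cyclopentan-1-one (both C5 epimers)
Conditions: LiCl, DMSO, H2O, 150 °C
Reagents that add atoms: none
Why: Krapcho dealkoxycarbonylation, in which chloride demethylates the ester, the carboxylate loses CO2 and the C10 enolate is protonated, removing the directing ester without touching either alkene; the configurations at C10 and C23 are immaterial because both centres are re-enolised in step 6.

Step 5
Reactants: 8
Product: 9 trimethyl{[(4R,5S)-2-methyl-5-(3-methylbut-2-en-1-yl)-4-(prop-1-en-2-yl)cyclopent-1-en-1-yl]oxy}silane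
Conditions: LiN(iPr)2, THF, −78 to 0 °C; Me3SiCl
Reagents that add atoms: chlorotrimethylsilane, C[Si](C)(C)Cl
Why: Kinetic deprotonation at the less hindered of the two tertiary α-hydrogens (C10–H) followed by O-silylation gives the tetrasubstituted silyl enol ether; a minor regioisomer with the double bond toward C23 leads to the same trione in step 6 and need not be removed.

Step 6
Reactants: 9; 10 malonyl dichloride
Product: 12 (7-exo)-4-hydroxy-5-methyl-1-(3-methylbut-2-en-1-yl)-7-(prop-1-en-2-yl)bicyclo[3.2.1]oct-3-ene-2,8-dione (rings A and B; C10 methyl and C23 prenyl at the bridgeheads; isopropenyl on C13 anti to the C7–C8–C24 bridge), via keto acid chloride 11 (not isolated)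
Conditions: 10, Et2O, −20 °C to rt; then aq KOH, BnEt3NCl, 0 °C; HCl to pH 2
Reagents that add atoms: malonyl dichloride (10), O=C(Cl)CC(=O)Cl
Why: Effenberger cyclisation, the α,α'-annulation of a cycloalkanone enol ether with malonyl dichloride known for cyclohexanone-derived enol ethers and applied here to the cyclopentanone homologue: C-acylation at C10 releases Me3SiCl, the ketone enolises toward C23 and the tethered acid chloride acylates C23 on the same face, which closes ring A and fixes C10 and C23; the bridge should form anti to the isopropenyl group because closure at C23 on the face of the neighbouring C13 substituent is hindered, leaving the isopropenyl group exo and cis to the prenyl group.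

Step 7
Reactants: 12; 13 (R)-2-methylbutanoic acid
Product: 15 the ring-C-open triketone: 12 carrying the (2R)-2-methylbutanoyl group on C7 (C3 of the bicycle) and drawn as the C8 enol, via enol ester 14 (not isolated)
Conditions: DCC, DMAP, CH2Cl2, 0 °C to rt
Reagents that add atoms: (R)-2-methylbutanoic acid (13), CC[C@@H](C)C(=O)O
Why: Carbodiimide-mediated O-acylation of the vinylogous acid followed by DMAP-mediated 1,3-acyl shift (the O-to-C migration known for 2-acylcycloalkane-1,3-diones) places the acyl group on C7; activation through the O-acylisourea and acylpyridinium, not through a ketene, should leave the (R)-centre of the acid intact.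

Step 8
Reactants: 15
Product: 17 the target CNP0207052.1, via C18 hydroperoxide 16 (not isolated)
Conditions: Fe(acac)3, PhSiH3, EtOH/THF, air admitted slowly, 0 °C to rt; then PPh3; dilute HCl wash
Reagents that add atoms: dioxygen, O=O
Why: An iron hydride formed from Fe(acac)3 and PhSiH3 in ethanol transfers a hydrogen atom to the CH2 terminus of the isopropenyl group, which as a 1,1-disubstituted alkene reacts faster than the trisubstituted prenyl alkene, and leaves the tertiary radical at C14. This radical closes ring C in a 5-exo-trig mode onto C17, the less substituted carbon of the prenyl alkene, forming the C14–C17 bond and a tertiary C18 radical that O2 captures; PPh3 reduces hydroperoxide 16 to the carbinol. The closest known reaction type is the Mukaiyama-type hydration of alkenes applied to a 1,6-diene, in which cyclisation of the first radical precedes oxygen capture. The cis fusion of ring C is not at stake, because the exo isopropenyl group on C13 and the bridgehead prenyl group on C23 lie on the same side of the rigid bicycle, so C17 is the only new stereocentre. Its configuration depends on the side to which the CMe2 terminus turns in the transition state: the target needs C18 on the face of ring C that carries C12 and C26, the two orientations differ little (C12 methylene against H-13 and C24), and the C17 epimer is expected as a co-product to be separated by chromatography. The step needs ring closure to outrun oxygen capture at C14, which the fixed proximity of radical and alkene and a low stationary oxygen concentration should secure, and the acidic triketone has to be released from iron by the acid wash.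

**Compound list**
1 | cyclopent-2-en-1-one | O=C1C=CCC1 | starting material
2 | 4,4,5,5-tetramethyl-2-(prop-1-en-2-yl)-1,3,2-dioxaborolane | CC(=C)B1OC(C)(C)C(C)(C)O1 | starting material
3 | (R)-3-(prop-1-en-2-yl)cyclopentan-1-one | O=C1CC[C@@H](C(C)=C)C1 | intermediate
4 | methyl (4R)-2-oxo-4-(prop-1-en-2-yl)cyclopentane-1-carboxylate | COC(=O)C1C[C@@H](C(C)=C)CC1=O | intermediate
5 | prenyl bromide | CC(C)=CCBr | starting material
6 | methyl (3S,4R)-3-(3-methylbut-2-en-1-yl)-2-oxo-4-(prop-1-en-2-yl)cyclopentane-1-carboxylate (prenyl trans to isopropenyl) | COC(=O)C1C[C@@H](C(C)=C)[C@H](CC=C(C)C)C1=O | intermediate (not isolated)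
7 | methyl (3S,4R)-1-methyl-3-(3-methylbut-2-en-1-yl)-2-oxo-4-(prop-1-en-2-yl)cyclopentane-1-carboxylate (both C1 epimers) | COC(=O)C1(C)C[C@@H](C(C)=C)[C@H](CC=C(C)C)C1=O | intermediate
8 | (2S,3R)-5-methyl-2-(3-methylbut-2-en-1-yl)-3-(prop-1-en-2-yl)cyclopentan-1-one (both C5 epimers) | CC1C[C@@H](C(C)=C)[C@H](CC=C(C)C)C1=O | intermediate
9 | trimethyl{[(4R,5S)-2-methyl-5-(3-methylbut-2-en-1-yl)-4-(prop-1-en-2-yl)cyclopent-1-en-1-yl]oxy}silane | C[Si](C)(C)OC1=C(C)C[C@@H](C(C)=C)[C@@H]1CC=C(C)C | intermediate
10 | malonyl dichloride | O=C(Cl)CC(=O)Cl | starting material
11 | 3-oxo-3-[1-methyl-2-oxo-3-prenyl-4-isopropenylcyclopentyl]propanoyl chloride (acyl group on C10 anti to the isopropenyl group) | O=C(Cl)CC(=O)[C@]1(C)C[C@@H](C(C)=C)[C@H](CC=C(C)C)C1=O | intermediate (not isolated)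
12 | (7-exo)-4-hydroxy-5-methyl-1-(3-methylbut-2-en-1-yl)-7-(prop-1-en-2-yl)bicyclo[3.2.1]oct-3-ene-2,8-dione | C1=C(O)[C@]2(C)C[C@@H](C(C)=C)[C@](CC=C(C)C)(C1=O)C2=O | intermediate
13 | (R)-2-methylbutanoic acid | CC[C@@H](C)C(=O)O | starting material
14 | enol (2R)-2-methylbutanoate of 12 (acyl on the C8 oxygen) | C1=C(OC(=O)[C@H](C)CC)[C@]2(C)C[C@@H](C(C)=C)[C@](CC=C(C)C)(C1=O)C2=O | intermediate (not isolated)
15 | ring-C-open triketone: 12 with the (2R)-2-methylbutanoyl group on C7 (isopropenyl on C13 exo, prenyl on C23) | CC[C@@H](C)C(=O)C1=C(O)[C@]2(C)C[C@@H](C(C)=C)[C@](CC=C(C)C)(C1=O)C2=O | intermediate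
16 | C18 hydroperoxide of the target (2-hydroperoxypropan-2-yl on C17) | CC[C@@H](C)C(=O)C1=C(O)[C@]2(C)C[C@H]3C(C)(C)[C@@H](C(C)(C)OO)C[C@@]3(C1=O)C2=O | intermediate (not isolated)
17 | target CNP0207052.1 (for the tautomer drawn: C3 R, C10 S, C13 S, C17 S, C23 S; 2-hydroxypropan-2-yl on C17 on the ring B face of ring C) | CC[C@@H](C)C(=O)C1=C(O)[C@]2(C)C[C@H]3C(C)(C)[C@@H](C(C)(C)O)C[C@@]3(C1=O)C2=O | target

**Step count and risk**

Total step count: 8. Longest linear sequence: 8 steps (from cyclopent-2-en-1-one).

Steps most likely to fail:

1. Step 8 (key step). Oxygen may capture the C14 radical before it reaches C17, giving the uncyclised hydrate. If oxygen is kept too low, the C18 radical may instead be reduced or lose a hydrogen atom. Hydrogen-atom transfer to the prenyl alkene and the weak facial bias at C17 cut further into the yield. The fallback separates ring closure from oxygenation. It sets out from 15: a cobalt-catalysed HAT cycloisomerisation under argon (Co(salen)Cl with the 3,5-di-tert-butyl salen ligand, PhSiH3, benzene, rt) should close ring C with no oxygen present and end by hydrogen-atom loss from a C18 methyl group, giving the ring-C-closed alkene with a prop-1-en-2-yl group on C17, F1, from which the C17 epimer is separated. Mukaiyama hydration of this 1,1-disubstituted alkene (Co(acac)2, PhSiH3, O2, THF/i-PrOH, then PPh3) then gives the tertiary alcohol, and the route is rejoined at 17.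

2. Step 6. In the more strained bicyclo[3.2.1] series, O-acylation of the enolised mono-acylated ketone (enol lactone formation) may outrun the second C-acylation. A first acylation on the isopropenyl face gives material that cannot close or closes to the endo diastereomer, and HCl may add to the alkenes. The fallback builds ring A stepwise by Claisen chemistry. It sets out from 7, using the C10 epimer whose ester is anti to the isopropenyl group (separated by chromatography). LiN(iPr)2 and acetaldehyde at −78 °C add a 1-hydroxyethyl group to C23 anti to the isopropenyl group, giving the aldol product F2. Dess–Martin periodinane oxidises it to the C23 methyl ketone F3. LiN(SiMe3)2 then forms the methyl ketone enolate (C7), which attacks the C10 ester (C8) in an intramolecular Claisen condensation driven by formation of the dione enolate. Acidification gives the trione, and the route is rejoined at 12.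

3. Step 2. Incomplete regioselectivity in the methoxycarbonylation (acylation next to C13) would carry through a regioisomer that ends with methyl and prenyl exchanged and is hard to separate. The fallback builds the directing ester into the acceptor. It sets out from boronate 2: commercial methyl 1-methyl-2-oxocyclopentane-1-carboxylate is dehydrogenated with IBX to the racemic enone methyl 1-methyl-2-oxocyclopent-3-ene-1-carboxylate F4. The rhodium/(R)-BINAP addition of 2 under the conditions of step 1 should then give, under catalyst control, methyl (4R)-1-methyl-2-oxo-4-(prop-1-en-2-yl)cyclopentane-1-carboxylate F5 as both C1 epimers; the remote C1 centre is removed in step 4. LiN(iPr)2 and prenyl bromide 5 alkylate the only enolisable position, and the route is rejoined at 7.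

**Further compounds**
F1 | step 8 | ring-C-closed alkene: 17 with a prop-1-en-2-yl group on C17 in place of the 2-hydroxypropan-2-yl group | CC[C@@H](C)C(=O)C1=C(O)[C@]2(C)C[C@H]3C(C)(C)[C@@H](C(C)=C)C[C@@]3(C1=O)C2=O
F2 | step 6 | methyl 3-(1-hydroxyethyl)-1-methyl-3-(3-methylbut-2-en-1-yl)-2-oxo-4-(prop-1-en-2-yl)cyclopentane-1-carboxylate (ester and hydroxyethyl both anti to isopropenyl; carbinol epimers) | COC(=O)[C@]1(C)C[C@@H](C(C)=C)[C@](CC=C(C)C)(C(C)O)C1=O
F3 | step 6 | methyl 3-acetyl-1-methyl-3-(3-methylbut-2-en-1-yl)-2-oxo-4-(prop-1-en-2-yl)cyclopentane-1-carboxylate (ester and acetyl both anti to isopropenyl) | COC(=O)[C@]1(C)C[C@@H](C(C)=C)[C@](CC=C(C)C)(C(C)=O)C1=O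
F4 | step 2 | methyl 1-methyl-2-oxocyclopent-3-ene-1-carboxylate (racemic) | COC(=O)C1(C)CC=CC1=O
F5 | step 2 | methyl (4R)-1-methyl-2-oxo-4-(prop-1-en-2-yl)cyclopentane-1-carboxylate (both C1 epimers) | COC(=O)C1(C)C[C@@H](C(C)=C)CC1=O
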